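**Plan**

1. Target: (2-hydroxy-4,6-dimethoxyphenyl)(7-hydroxy-2,2-dimethyl-2H-chromen-5-yl)methanone. Ring A is the 2-hydroxy-4,6-dimethoxyphenyl ring, ring B the benzene ring of the chromene, ring C the pyran.
2. Cuts, in order: (a) ring C at O1–C2 and C4–C4a (retro oxa-6π electrocyclization / retro propargyl Claisen) to the aryl 1,1-dimethylpropargyl ether 7; (b) the ether O–C bond, to triol 6; (c) two benzyl–O bonds and one methyl–O bond, to ketone 5; (d) the bond from the carbonyl carbon to ring A, to 1 and 2.
3. Forward: rings A and B are bought as benzenes and joined at the carbonyl carbon (steps 1 and 2). All phenols are set free in one operation (step 3), one ring B phenol is etherified (step 4), and ring C is closed last by a thermal cascade that gives the unprotected target (step 5).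
4. Enabling feature: O1 sits on C8a of ring B next to the unsubstituted C4a, which is ortho to the C5 aroyl group (acceptor) and para to the C7 hydroxyl (donor). Both should steer the [3,3] shift to C4a, whereas an electrophilic chromenylation (prenal condensation) would be expected at C8, between the two oxygens. Rearomatisation of ring B drives the O1–C2 closure.
5. Stereochemistry: the target has no stereocentre (C2 carries two methyl groups) and its C3=C4 alkene is cis by the ring. The carbinol centre of 4 is racemic and is removed in step 2.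

Key step: step 5

Remark: 1 and 2 are taken as purchased; the two ring B hydroxyls of 6 are equivalent, so step 4 is run with a slight deficiency of the alkylating agent and unreacted 6 is recycled.

**Route**

Step 1
Reactants: 1 1,3,5-trimethoxybenzene; 2 3,5-bis(benzyloxy)benzaldehyde
Product: 4 racemic [3,5-bis(benzyloxy)phenyl](2,4,6-trimethoxyphenyl)methanol, via 2,4,6-trimethoxyphenyllithium 3 (not isolated)
Conditions: n-BuLi, THF, 0 °C to rt; then 2, −78 °C to rt; then H2O
Reagents that add atoms: none
Why: Ortho-lithiation of 1 between two methoxy groups (all three ring positions are equivalent) should give 3, whose 1,2-addition to the aldehyde gives the diarylmethanol; the new carbinol centre forms racemic and is erased in step 2.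

Step 2
Reactants: 4 racemic [3,5-bis(benzyloxy)phenyl](2,4,6-trimethoxyphenyl)methanol
Product: 5 [3,5-bis(benzyloxy)phenyl](2,4,6-trimethoxyphenyl)methanone
Conditions: activated MnO2 (excess), CH2Cl2, rt
Reagents that add atoms: none
Why: Oxidation of a doubly benzylic alcohol by MnO2 is reliable, and the neutral conditions avoid ionisation of the acid-labile, electron-rich benzhydrol while leaving the benzyl and methyl ethers untouched.

Step 3
Reactants: 5 [3,5-bis(benzyloxy)phenyl](2,4,6-trimethoxyphenyl)methanone
Product: 6 (3,5-dihydroxyphenyl)(2-hydroxy-4,6-dimethoxyphenyl)methanone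
Conditions: BCl3 (excess), pentamethylbenzene, CH2Cl2, −78 °C to 0 °C; then H2O
Reagents that add atoms: none
Why: Lewis-acid ether cleavage by BCl3 should remove both benzyl groups (the benzyl cations being trapped by pentamethylbenzene) and, by chelation to the ketone oxygen, exactly one of the two equivalent ortho methoxy groups of ring A, the boron chelate then shielding the remaining ortho and para methoxy groups.

Step 4
Reactants: 6 (3,5-dihydroxyphenyl)(2-hydroxy-4,6-dimethoxyphenyl)methanone
Product: 7 {3-hydroxy-5-[(2-methylbut-3-yn-2-yl)oxy]phenyl}(2-hydroxy-4,6-dimethoxyphenyl)methanone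
Conditions: 3-chloro-3-methylbut-1-yne (0.9 equiv), DBU, CuCl2 (cat.), MeCN, 0 °C
Reagents that add atoms: 3-chloro-3-methylbut-1-yne, CC(C)(Cl)C#C
Why: Copper-catalysed propargylic substitution should O-alkylate a ring B phenoxide at the tertiary carbon at 0 °C, far below the rearrangement temperature, while the ring A hydroxyl, hydrogen-bonded to the ketone and flanked by the diaryl ketone, should stay free; the deficiency of chloride limits double alkylation of the two equivalent ring B hydroxyls.

Step 5
Reactants: 7 {3-hydroxy-5-[(2-methylbut-3-yn-2-yl)oxy]phenyl}(2-hydroxy-4,6-dimethoxyphenyl)methanone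
Product: 11 (2-hydroxy-4,6-dimethoxyphenyl)(7-hydroxy-2,2-dimethyl-2H-chromen-5-yl)methanone, via allenyl dienone 8 (not isolated), via ortho-allenylphenol 9 (not isolated), via ortho-quinone methide 10 (not isolated)
Conditions: N,N-diethylaniline, 170 °C, argon
Reagents that add atoms: none
Why: A [3,3] sigmatropic (aryl propargyl ether Claisen) shift bonds the alkyne terminus to the ring B carbon that becomes C4a and gives allenyl dienone 8, which enolises to 9; a [1,5]-hydrogen shift from the phenol O–H to the central allene carbon then gives the (Z)-ortho-quinone methide 10, a 1-oxatriene. The closest known reaction type is the thermal rearrangement of aryl 1,1-dimethylpropargyl ethers to 2,2-dimethyl-2H-chromenes. Ring C is closed by a thermal disrotatory oxa-6π electrocyclization of 10 that forms the O1–C2 bond and is driven by rearomatisation of ring B. No stereocentre arises because C2 carries two methyl groups, and the Z geometry of the exocyclic alkene needed for closure follows from hydrogen delivery on the oxygen side. The step needs the [3,3] shift to go to the carbon between the ether oxygen and the aroyl group and not to the carbon between the two oxygens; the meta aroyl group (which directs towards itself) and the meta hydroxyl (which directs to its para position) both favour the required carbon. The gem-dimethyl group lowers the temperature needed, and the free phenols are expected to be tolerated under these neutral conditions.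

**Compound list**

1 | 1,3,5-trimethoxybenzene | COc1cc(OC)cc(OC)c1 | starting material
2 | 3,5-bis(benzyloxy)benzaldehyde | O=Cc1cc(OCc2ccccc2)cc(OCc2ccccc2)c1 | starting material
3 | 2,4,6-trimethoxyphenyllithium | [Li]c1c(OC)cc(OC)cc1OC | intermediate (not isolated)
4 | racemic [3,5-bis(benzyloxy)phenyl](2,4,6-trimethoxyphenyl)methanol | COc1cc(OC)c(C(O)c2cc(OCc3ccccc3)cc(OCc3ccccc3)c2)c(OC)c1 | intermediate
5 | [3,5-bis(benzyloxy)phenyl](2,4,6-trimethoxyphenyl)methanone | COc1cc(OC)c(C(=O)c2cc(OCc3ccccc3)cc(OCc3ccccc3)c2)c(OC)c1 | intermediate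
6 | (3,5-dihydroxyphenyl)(2-hydroxy-4,6-dimethoxyphenyl)methanone | COc1cc(O)c(C(=O)c2cc(O)cc(O)c2)c(OC)c1 | intermediate
7 | {3-hydroxy-5-[(2-methylbut-3-yn-2-yl)oxy]phenyl}(2-hydroxy-4,6-dimethoxyphenyl)methanone | COc1cc(O)c(C(=O)c2cc(O)cc(OC(C)(C)C#C)c2)c(OC)c1 | intermediate
8 | racemic 3-hydroxy-5-(2-hydroxy-4,6-dimethoxybenzoyl)-6-(3-methylbuta-1,2-dien-1-yl)cyclohexa-2,4-dien-1-one | O=C1C=C(O)C=C(C(=O)c2c(O)cc(OC)cc2OC)C1C=C=C(C)C | intermediate (not isolated)
9 | [3,5-dihydroxy-2-(3-methylbuta-1,2-dien-1-yl)phenyl](2-hydroxy-4,6-dimethoxyphenyl)methanone | COc1cc(O)c(C(=O)c2cc(O)cc(O)c2C=C=C(C)C)c(OC)c1 | intermediate (not isolated)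
10 | (6Z)-3-hydroxy-5-(2-hydroxy-4,6-dimethoxybenzoyl)-6-(3-methylbut-2-en-1-ylidene)cyclohexa-2,4-dien-1-one | O=C1C=C(O)C=C(C(=O)c2c(O)cc(OC)cc2OC)/C1=C/C=C(C)C | intermediate (not isolated)
11 | (2-hydroxy-4,6-dimethoxyphenyl)(7-hydroxy-2,2-dimethyl-2H-chromen-5-yl)methanone | COc1cc(O)c(C(=O)c2cc(O)cc3c2C=CC(C)(C)O3)c(OC)c1 | target

**Step count and risks**

Total step count: 5. Longest linear sequence: 5 steps (1 or 2 to 11).

Steps most likely to fail:

1. Step 5. The [3,3] shift may go in part to the ring B carbon between the two oxygens, and the dienone and quinone methide intermediates may oligomerise at the high temperature. The fallback sets out from 2 and comes back to the route at 11, with the regiochemistry fixed by a halogen and not by the sigmatropic shift. Bromination of 2 with NBS in MeCN, ortho to the formyl group, should give 3,5-bis(benzyloxy)-2-bromobenzaldehyde F1. Addition of 3 at −78 °C should give racemic [3,5-bis(benzyloxy)-2-bromophenyl](2,4,6-trimethoxyphenyl)methanol F2, and MnO2 then gives [3,5-bis(benzyloxy)-2-bromophenyl](2,4,6-trimethoxyphenyl)methanone F3. BCl3 with pentamethylbenzene, as in step 3, should give (2-bromo-3,5-dihydroxyphenyl)(2-hydroxy-4,6-dimethoxyphenyl)methanone F4. Heck coupling of F4 with 2-methylbut-3-en-2-ol (Pd(OAc)2, P(o-tol)3, Et3N, DMF, 100 °C) should give {3,5-dihydroxy-2-[(E)-3-hydroxy-3-methylbut-1-en-1-yl]phenyl}(2-hydroxy-4,6-dimethoxyphenyl)methanone F5. Acid-induced dehydration of F5 (PPTS, toluene, 80 °C) to the ortho-quinone methide and its oxa-6π closure then lead to 11.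

2. Step 4. Both equivalent ring B hydroxyls may be alkylated, the ring A hydroxyl may react, and the product distribution is statistical at best. The fallback sets out from aryllithium 3 (made from 1 as in step 1) and the purchased, already differentiated methyl 3-(benzyloxy)-5-hydroxybenzoate F6, and comes back to the route at 11. F6 has only one free phenol, and its propargylation under the conditions of step 4 should give methyl 3-(benzyloxy)-5-[(2-methylbut-3-yn-2-yl)oxy]benzoate F7. The thermal rearrangement of F7 (N,N-diethylaniline, 170 °C), directed towards the ester and para to the benzyloxy group, should give methyl 7-(benzyloxy)-2,2-dimethyl-2H-chromene-5-carboxylate F8. Addition of one equivalent of 3 to the ester at −78 °C should stop at the hindered ketone [7-(benzyloxy)-2,2-dimethyl-2H-chromen-5-yl](2,4,6-trimethoxyphenyl)methanone F9. BCl3 with pentamethylbenzene at −78 °C should then remove the benzyl group and one ortho methyl group and give 11.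

3. Step 3. Liberated benzyl cations may re-attack the electron-rich rings, and a second methyl ether may be lost under the excess of Lewis acid. The fallback sets out from 5 and comes back to the route at 6, separating the two deprotections. Hydrogenolysis of 5 (H2, palladium on carbon, EtOAc, rt) should give (3,5-dihydroxyphenyl)(2,4,6-trimethoxyphenyl)methanone F10 with no benzyl cation formed. A small excess of BCl3 alone (CH2Cl2, −78 °C to 0 °C) should then cleave one ortho methyl ether by chelation and give 6.

**Further compounds**

F1 | step 5 | 3,5-bis(benzyloxy)-2-bromobenzaldehyde | O=Cc1cc(OCc2ccccc2)cc(OCc2ccccc2)c1Br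
F2 | step 5 | racemic [3,5-bis(benzyloxy)-2-bromophenyl](2,4,6-trimethoxyphenyl)methanol | COc1cc(OC)c(C(O)c2cc(OCc3ccccc3)cc(OCc3ccccc3)c2Br)c(OC)c1
F3 | step 5 | [3,5-bis(benzyloxy)-2-bromophenyl](2,4,6-trimethoxyphenyl)methanone | COc1cc(OC)c(C(=O)c2cc(OCc3ccccc3)cc(OCc3ccccc3)c2Br)c(OC)c1
F4 | step 5 | (2-bromo-3,5-dihydroxyphenyl)(2-hydroxy-4,6-dimethoxyphenyl)methanone | COc1cc(O)c(C(=O)c2cc(O)cc(O)c2Br)c(OC)c1
F5 | step 5 | {3,5-dihydroxy-2-[(E)-3-hydroxy-3-methylbut-1-en-1-yl]phenyl}(2-hydroxy-4,6-dimethoxyphenyl)methanone | COc1cc(O)c(C(=O)c2cc(O)cc(O)c2/C=C/C(C)(C)O)c(OC)c1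
F6 | step 4 | methyl 3-(benzyloxy)-5-hydroxybenzoate | COC(=O)c1cc(O)cc(OCc2ccccc2)c1
F7 | step 4 | methyl 3-(benzyloxy)-5-[(2-methylbut-3-yn-2-yl)oxy]benzoate | COC(=O)c1cc(OCc2ccccc2)cc(OC(C)(C)C#C)c1
F8 | step 4 | methyl 7-(benzyloxy)-2,2-dimethyl-2H-chromene-5-carboxylate | COC(=O)c1cc(OCc2ccccc2)cc2c1C=CC(C)(C)O2
F9 | step 4 | [7-(benzyloxy)-2,2-dimethyl-2H-chromen-5-yl](2,4,6-trimethoxyphenyl)methanone | COc1cc(OC)c(C(=O)c2cc(OCc3ccccc3)cc3c2C=CC(C)(C)O3)c(OC)c1
F10 | step 3 | (3,5-dihydroxyphenyl)(2,4,6-trimethoxyphenyl)methanone | COc1cc(OC)c(C(=O)c2cc(O)cc(O)c2)c(OC)c1
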